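| flask | J | Z | remark | time |
|---|---|---|---|---|
| maple | 0.042 M | 3.6 mM (held) | run made earlier |  |
| ash | 0.063 M | 3.6 mM (held) | run made earlier |  |
| flask | 0.084 M | 3.6 mM (held) |  | 5.0 h |

| run | time / h | L / % | D / % |
|---|---|---|---|
| maple | 0.333 | 8.4 | 0 |
| maple | 1.00 | 37.1 | 27.4 |
| maple | 2.00 | 57.4 | 50.2 |
| maple | 2.50 | 60.1 | 52.8 |
| maple | 4.00 | 60.5 | 53.9 |
| maple | 5.00 | 60.3 | 52.9 |
| ash | 0.833 | 18.9 | 12.8 |
| ash | 1.50 | 38.0 | 31.3 |
| ash | 2.50 | 44.9 | 40.5 |
| ash | 3.00 | 44.5 | 40.4 |
| ash | 4.00 | 45.9 | 40.1 |
| ash | 5.00 | 45.5 | 41.4 |

(standard deviation of a reading: 0.5 percentage points)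

* how much L and D together there is at 5.0 h, in percent of the J charged
* concentration of Q in solution at 5.0 h, in percent of saturation

- what is said of L includes D
- J, D is a solid; its amount is given per volume of the solution
- at the start none of J is in solution
- at the start none of Z is in solution
- Q is what J becomes in solution
- Q means what is dissolved; the solid is not counted in it

1. J that has gone elsewhere for good cannot be waited back. Maple reads flat near 60.3% and ash near 45.5% from 2.50 h on, so my decision about the next run concerns the charge, not the stirring time.

2. I measure the charge by the plateau: the share of J not found in L, divided by the share found. This is W, the inverse of a selectivity for L, and y is one over one plus W, for small W and large alike. Maple reads 0.658 and ash 1.20, which is a rise by a factor of 1.82 for a charge raised by a factor of 1.50.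

3. I continue that line, at 25.7 /M, to the flask at 0.084 M. The flask's loss ratio W comes to 1.74, so y is 36.5%. On this line the extra 21.0 mM of J over ash buys 2.02 mM of L, so I run this flask as a test of W, not for its L. I read the flat plateaus, with Z held, as a sign that no Q stands waiting, so I expect c_Q close to zero in this flask.

4. The forecast says 34.5% and 100% of saturation: "With solid J, solid D and fixed Z, everything is pinned". Its y lies 2 percentage points below mine, and on c_Q we are opposed.

5. The flask gives 36.3%, with c_Q at 0% of saturation.

    J ⇌ Q, rate k1*(cs1 - [Q]) while solid is left; crystals form when [Q] > cs1 (solubility = 39.0 mM, k = 2.60 × 10⁻⁴ /s)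
    Z ⇌ E, rate k2*(csat - [E]) (kL = 0.00420 /s)
    Q + E → L (k = 0.210 /M/s)
    2 J → G (k = 0.00770 /M/s)
    D ⇌ L, rate k5*(cs5 - [L]) while solid is left; crystals form when [L] > cs5 (solubility = 2.90 mM, k = 0.00470 /s)

6. Taking away the conversion of 2 J into G lifts y in this flask from 36.3% to 99.5%, so that step is the main reason for the loss. In this flask W is therefore G over L: at 5.00 h it holds G at 63.7% of the J charged, each G counted as the two J it holds, against L at 36.3%, a ratio of 1.75, where I carried 1.74.

7. The same flask stopped at 80 min has its G at 63.7% already. W allows 36.5%, and with 9.9% of the charge still there as Q, y should read 26.6%. It computes to 26.4%.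

All runs were generated by integration with made-up constants, and the scatter is random.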